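The readings were generated by integration for substances that don't exist; noise was put on by code.

Carry forward how fast standing Q eats D, and read it from the run shortest of L.

| setting | epsilon | theta | alpha | zeta | violet | ochre | grey | teal |
|---|---|---|---|---|---|---|---|---|
| Q | 0.25 M | 0.25 M | 0.25 M | 0.25 M | 0.25 M (fed, over 20 h) | 0.25 M | 0.25 M | 0.25 M |
| E | 1.8 equiv | 0.90 equiv | 1.4 equiv | 1.8 equiv | 1.80 equiv | 1.80 equiv | 1.80 equiv (fed, over 20 h) | 1.80 equiv (in portions, 2, over 20 h) |
| L | 2 equiv | 2 equiv | 2 equiv | 1 equiv | 2.00 equiv | 2.00 equiv | 2.00 equiv | 2.00 equiv |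
| remark | run made earlier | run made earlier | run made earlier | run made earlier | all else is in the flask from the start; the feed brings no volume worth counting | everything together at the start | all else is in the flask from the start; the feed brings no volume worth counting | first portion at the start, last at 20 h |
| time |  |  |  |  | 25 h | 25 h | 25 h | 25 h |

* the flask with the highest amount of D, in percent of the Q charged ("all alike" if they lie within 1.5 percentage points) (violet / ochre / grey / teal / all alike)
* final D, as a percentage of the Q charged, in violet
* final D, as a percentage of the Q charged, in ochre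
* final D, as a percentage of the Q charged, in grey
* final D, as a percentage of the Q charged, in teal

- a species is counted by the Q in it: one Z or G counts as two
- candidate steps: Q + L -> J; L + E -> X; J + X -> D; 2 J -> Z; Q + D -> G

epsilon run (percent of the Q charged): time / h: D / % = 4.00: 28.4; 8.00: 26.2; 12.0: 23.0; 15.0: 20.6; 20.0: 18.4; 25.0: 17.4

theta run (percent of the Q charged): time / h: D / % = 1.33: 7.7; 4.00: 26.2; 8.00: 34.1; 10.0: 35.6; 15.0: 38.3; 20.0: 38.6

alpha run (percent of the Q charged): time / h: D / % = 3.00: 24.4; 6.00: 31.7; 10.0: 31.1; 12.0: 30.8; 15.0: 29.8; 20.0: 29.2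

These runs differ in E, and their readings at 20.0 h rise from 18.4% through 29.2% to 38.6% as E falls. Among the candidate steps, Q + D to G can remove D once it has formed. Zeta shows D falling:

zeta run (percent of the Q charged): time / h: D / % = 4.00: 11.6; 8.00: 7.6; 12.0: 4.2; 15.0: 2.5; 20.0: 0.9

Read its rows as logarithmic slopes. The first span gives 0.106 h⁻¹. The span from 12.0 h to 20.0 h gives a steeper 0.193 h⁻¹. Take the later one, judging that fresh D counts for less there; it remains a reading, with a scatter of 0.3 percentage points on each point. Guess the fraction of Q standing in zeta as 0.5. The erosion coefficient is then 0.385 h⁻¹, the pseudo-first-order loss of D per hour per unit fraction of Q standing.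

Now reckon violet. Assume the same fraction 0.5 of Q stands in violet through the 5.00 h after the feed, so by the coefficient D keeps a fraction 0.382. Guess violet's D at the end of the feed as zeta's 11.6% at 4.00 h; my estimate for violet is then 4.43%. For ochre take epsilon's 17.4%, and for teal, whose first portion matches theta's 0.90 equiv of E, take theta's 38.6%, which stands above my violet and ochre values.

The forecast also names teal, with violet 13%, ochre 17.4%, grey 33% and teal 38.7%. Its violet value stands above mine, on the grounds that “L goes to X before Q arrives, and late Q eats D”.

The flasks give violet 3.72%, ochre 17.4%, grey 36.1% and teal 39.3%, with teal highest.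

    Q + L → J (k = 1.02 M⁻¹ h⁻¹)
    L + E → X (k = 1.28 M⁻¹ h⁻¹)
    J + X → D (k = 4.88 M⁻¹ h⁻¹)
    2 J → Z (k = 0.952 M⁻¹ h⁻¹)
    Q + D → G (k = 1.88 M⁻¹ h⁻¹)

In violet, where L is the limiting reagent, half of the L + E turnover up to 25 h is done by 1.29 h, but half of the J + X turnover up to 25 h takes until 9.27 h. The coefficient, applied to violet's 6.60% of D at 20.0 h with Q going from 48.6% to 41.2%, gives 2.78%, beside the simulated 3.72%. In grey, Q is 0.411% at 20.0 h, so the same coefficient gives a correction of 0.29 points, and grey's D reads 36.2% at 20.0 h and 36.1% at 25.0 h.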